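**Retrosynthetic overview**

1. The strategy rests on rings A and D being the same 4-hydroxy-3-methoxyphenyl group, each bonded to an oxygen-bearing benzylic carbon (G1, the carbinol carbon of the arylglycerol unit; C2 of the dihydrobenzofuran) whose neighbour is a CH carrying CH2OH (G2, the carbon bearing the ring B ether oxygen; C3 on ring C). The ring A–G1 and ring D–C2 bonds are cut together, giving one lactone dialdehyde and two equivalents of one aryl bromide.
2. Before that, the O1–C2 bond of the dihydrofuran ring is cut to a MOM-protected ring C phenol and a C2 carbinol; it is closed last, by acid, through the ring D benzylic cation, trans to the C3 substituent.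
3. The dialdehyde comes from a diol, and this from a trans-3,4-dibenzyl lactone cut at the lactone C3–CH2 bond into the enolate of a (4R)-4-benzyl lactone (ring B part) and a ring C benzyl bromide.
4. G2 is set by Mitsunobu etherification of vanillin with a chiral-pool glycerol derivative, lactone C4 by asymmetric hydrogenation of a Stobbe half-ester, and C3 by Evans benzyloxymethylation of an arylacetyl imide made from 5-bromovanillin.
5. Ring order: lactone ring (step 5), then dihydrofuran ring (step 22); the four benzene rings come from the starting materials.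

Key step: step 21

Assumption: in step 4 the (4S,5S)-MOD-DIOP rhodium catalyst is taken to give the (R)-succinate half-ester, as expected for arylidenesuccinic half-esters; if a first run shows the opposite sense, the (4R,5R) ligand is used and nothing else changes.

Abbreviations: TBDPS = tert-butyldiphenylsilyl; TBS = tert-butyldimethylsilyl; MOM = methoxymethyl; Bn = benzyl; MOD-DIOP = 4,5-bis{[bis(4-methoxy-3,5-dimethylphenyl)phosphino]methyl}-2,2-dimethyl-1,3-dioxolane. TBDPS is used on the two CH2O arms because it survives the acid of steps 15 and 22 and does not chelate.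

**Ring B lactone fragment (steps 1–5)**

Step 1
Reactants: 1 (2R)-3-(benzyloxy)propane-1,2-diol
Product: 2 (2S)-1-(benzyloxy)-3-[(tert-butyldiphenylsilyl)oxy]propan-2-ol
Conditions: TBDPSCl (1.05 equiv), imidazole, CH2Cl2, 0 °C
Reagents that add atoms: tert-butyl(chloro)diphenylsilane, CC(C)(C)[Si](Cl)(c1ccccc1)c1ccccc1
Why: Selective silyl ether formation, in which the bulky chlorosilane reacts at the primary hydroxyl far faster than at the secondary one; the stereocentre is untouched and its descriptor changes from R to S only through the priority change.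

Step 2
Reactants: 2 (2S)-1-(benzyloxy)-3-[(tert-butyldiphenylsilyl)oxy]propan-2-ol; 3 vanillin
Product: 4 4-{[(2R)-1-(benzyloxy)-3-(TBDPS-oxy)propan-2-yl]oxy}-3-methoxybenzaldehyde
Conditions: PPh3, DIAD, THF, 0 °C to rt
Reagents that add atoms: none
Why: Mitsunobu etherification, in which the acidic phenol of vanillin displaces the oxyphosphonium group of 2 in an SN2 step with inversion, setting G2 in the configuration of the target (R in 4).

Step 3
Reactants: 4 4-{[(2R)-1-(benzyloxy)-3-(TBDPS-oxy)propan-2-yl]oxy}-3-methoxybenzaldehyde; 5 dimethyl succinate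
Product: 6 (3E)-4-[4-{[(2R)-1-(benzyloxy)-3-(TBDPS-oxy)propan-2-yl]oxy}-3-methoxyphenyl]-3-(methoxycarbonyl)but-3-enoic acid
Conditions: KOtBu, tBuOH/THF, 50 °C; then 1 M HCl to pH 3, 0 °C
Reagents that add atoms: none
Why: Stobbe condensation, in which the succinate enolate adds to the aldehyde, the alkoxide lactonises and E1cB ring opening gives the E half-ester, while the silyl, benzyl and aryl ethers are inert to tert-butoxide.

Step 4
Reactants: 6 (3E)-4-[4-{[(2R)-1-(benzyloxy)-3-(TBDPS-oxy)propan-2-yl]oxy}-3-methoxyphenyl]-3-(methoxycarbonyl)but-3-enoic acid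
Product: 7 (3R)-4-[4-{[(2R)-1-(benzyloxy)-3-(TBDPS-oxy)propan-2-yl]oxy}-3-methoxyphenyl]-3-(methoxycarbonyl)butanoic acid
Conditions: H2 (5 atm), [Rh(cod)Cl]2 (0.5 mol%), (4S,5S)-MOD-DIOP (1.1 mol%), Et3N (1 equiv), MeOH, 30 °C
Reagents that add atoms: none
Why: Rhodium-catalysed asymmetric hydrogenation of an itaconate-type half-ester, in which carboxylate and alkene bind the metal and the C2-symmetric diphosphine selects the alkene face, setting the future lactone C4 as R; the homogeneous catalyst does not cleave the benzyl ether.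

Step 5
Reactants: 7 (3R)-4-[4-{[(2R)-1-(benzyloxy)-3-(TBDPS-oxy)propan-2-yl]oxy}-3-methoxyphenyl]-3-(methoxycarbonyl)butanoic acid
Product: 9 (4R)-4-[[4-{[(2R)-1-(benzyloxy)-3-(TBDPS-oxy)propan-2-yl]oxy}-3-methoxyphenyl]methyl]oxolan-2-one, via hydroxy acid 8 (not isolated)
Conditions: KOH (1 equiv), EtOH; Ca(BH4)2 (from CaCl2 and NaBH4), EtOH, −10 °C to rt; then 2 M HCl, rt
Reagents that add atoms: none
Why: Chemoselective reduction of the ester beside a carboxylate salt by Ca(BH4)2, followed by acid-catalysed lactonisation (5-exo-trig acyl substitution) of hydroxy acid 8; the stereocentre is not touched.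

**Ring C benzyl bromide fragment (steps 6–16)**

Step 6
Reactants: 10 5-bromovanillin
Product: 11 3-bromo-5-methoxy-4-(methoxymethoxy)benzaldehyde
Conditions: MOMCl, iPr2NEt, CH2Cl2, 0 °C to rt
Reagents that add atoms: chloromethyl methyl ether, COCCl
Why: O-Alkylation of the phenol (Williamson-type acetal formation) installs the methoxymethyl ether that releases the ring C phenol under acid in step 22.

Step 7
Reactants: 11 3-bromo-5-methoxy-4-(methoxymethoxy)benzaldehyde
Product: 12 [3-bromo-5-methoxy-4-(methoxymethoxy)phenyl]methanol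
Conditions: NaBH4, MeOH, 0 °C
Reagents that add atoms: none
Why: Borohydride reduction of the aryl aldehyde to the benzylic alcohol; the aryl bromide and the acetal are inert.

Step 8
Reactants: 12 [3-bromo-5-methoxy-4-(methoxymethoxy)phenyl]methanol
Product: 13 {[3-bromo-5-methoxy-4-(methoxymethoxy)phenyl]methoxy}(tert-butyl)dimethylsilane
Conditions: TBSCl, imidazole, DMF, rt
Reagents that add atoms: tert-butyl(chloro)dimethylsilane, CC(C)(C)[Si](C)(C)Cl
Why: Silyl ether formation masks the benzylic alcohol with a group that can later be removed in the presence of a TBDPS ether.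

Step 9
Reactants: 13 {[3-bromo-5-methoxy-4-(methoxymethoxy)phenyl]methoxy}(tert-butyl)dimethylsilane
Product: 14 ethyl 2-[5-(TBS-oxymethyl)-3-methoxy-2-(methoxymethoxy)phenyl]acetate
Conditions: BrZnCH2CO2Et (from ethyl bromoacetate and Zn, THF), Pd(dba)2 (2 mol%), P(tBu)3 (2 mol%), THF, rt
Reagents that add atoms: ethyl bromoacetate (used as its zinc reagent BrZnCH2CO2Et), CCOC(=O)CBr
Why: Palladium-catalysed cross-coupling of an aryl bromide with a zinc ester enolate (Reformatsky reagent, Negishi-type alpha-arylation) runs under nearly neutral conditions that spare the acetal and the silyl ether.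

Step 10
Reactants: 14 ethyl 2-[5-(TBS-oxymethyl)-3-methoxy-2-(methoxymethoxy)phenyl]acetate
Product: 15 2-[5-(TBS-oxymethyl)-3-methoxy-2-(methoxymethoxy)phenyl]acetic acid
Conditions: LiOH, THF/H2O, rt; then 1 M HCl to pH 4, 0 °C
Reagents that add atoms: lithium hydroxide, [Li+].[OH-]
Why: Saponification of the ethyl ester; hydroxide at room temperature and a cold, weakly acidic work-up leave the silyl ether and the acetal intact.

Step 11
Reactants: 15 2-[5-(TBS-oxymethyl)-3-methoxy-2-(methoxymethoxy)phenyl]acetic acid; 16 (4R)-4-benzyl-1,3-oxazolidin-2-one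
Product: 18 (4R)-4-benzyl-3-{2-[5-(TBS-oxymethyl)-3-methoxy-2-(methoxymethoxy)phenyl]acetyl}-1,3-oxazolidin-2-one, via mixed pivalic anhydride 17 (not isolated)
Conditions: tBuCOCl, Et3N, THF, −20 °C; then 16, LiCl, rt
Reagents that add atoms: none
Why: N-Acylation of the oxazolidinone through the mixed pivalic anhydride 17 under LiCl/Et3N activation, the usual entry to an Evans imide.

Step 12
Reactants: 18 (4R)-4-benzyl-3-{2-[5-(TBS-oxymethyl)-3-methoxy-2-(methoxymethoxy)phenyl]acetyl}-1,3-oxazolidin-2-one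
Product: 20 (4R)-4-benzyl-3-{(2S)-3-(benzyloxy)-2-[5-(TBS-oxymethyl)-3-methoxy-2-(methoxymethoxy)phenyl]propanoyl}-1,3-oxazolidin-2-one, via sodium enolate 19 (not isolated)
Conditions: NaN(SiMe3)2, THF, −78 °C; BnOCH2Cl, −78 to −40 °C
Reagents that add atoms: benzyl chloromethyl ether, ClCOCc1ccccc1
Why: Evans alkylation, in which the chelated Z sodium enolate 19 is attacked by the chloromethyl ether on the face opposite the C4 benzyl group of the (R)-auxiliary, setting the side-chain carbon (the future C3 of the dihydrobenzofuran) as S.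

Step 13
Reactants: 20 (4R)-4-benzyl-3-{(2S)-3-(benzyloxy)-2-[5-(TBS-oxymethyl)-3-methoxy-2-(methoxymethoxy)phenyl]propanoyl}-1,3-oxazolidin-2-one
Product: 21 (2R)-3-(benzyloxy)-2-[5-(TBS-oxymethyl)-3-methoxy-2-(methoxymethoxy)phenyl]propan-1-ol
Conditions: LiBH4, THF/MeOH, 0 °C
Reagents that add atoms: none
Why: Reductive cleavage of the imide with LiBH4 gives the primary alcohol without touching the alpha stereocentre (R only through the priority change) and releases the auxiliary.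

Step 14
Reactants: 21 (2R)-3-(benzyloxy)-2-[5-(TBS-oxymethyl)-3-methoxy-2-(methoxymethoxy)phenyl]propan-1-ol
Product: 22 tert-butyl{(2S)-3-(benzyloxy)-2-[5-(TBS-oxymethyl)-3-methoxy-2-(methoxymethoxy)phenyl]propoxy}diphenylsilane
Conditions: TBDPSCl, imidazole, DMF, rt
Reagents that add atoms: tert-butyl(chloro)diphenylsilane, CC(C)(C)[Si](Cl)(c1ccccc1)c1ccccc1
Why: Silyl ether formation at the primary hydroxyl with the acid-stable, non-chelating TBDPS group that stays until step 23.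

Step 15
Reactants: 22 tert-butyl{(2S)-3-(benzyloxy)-2-[5-(TBS-oxymethyl)-3-methoxy-2-(methoxymethoxy)phenyl]propoxy}diphenylsilane
Product: 23 {3-[(2S)-1-(benzyloxy)-3-(TBDPS-oxy)propan-2-yl]-5-methoxy-4-(methoxymethoxy)phenyl}methanol
Conditions: PPTS (0.2 equiv), MeOH, rt
Reagents that add atoms: none
Why: Acid-catalysed methanolysis cleaves the primary TBS ether selectively, because the TBDPS ether and the aryl methoxymethyl acetal react far more slowly under pyridinium catalysis.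

Step 16
Reactants: 23 {3-[(2S)-1-(benzyloxy)-3-(TBDPS-oxy)propan-2-yl]-5-methoxy-4-(methoxymethoxy)phenyl}methanol
Product: 24 1-[(2S)-1-(benzyloxy)-3-(TBDPS-oxy)propan-2-yl]-5-(bromomethyl)-3-methoxy-2-(methoxymethoxy)benzene
Conditions: CBr4, PPh3, CH2Cl2, 0 °C
Reagents that add atoms: carbon tetrabromide, BrC(Br)(Br)Br
Why: Appel bromination converts the benzylic alcohol into the bromide under neutral conditions that leave the acetal and both ethers intact; the bromide is used at once.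

**Assembly and endgame (steps 17–24)**

Step 17
Reactants: 9 (4R)-4-[[4-{[(2R)-1-(benzyloxy)-3-(TBDPS-oxy)propan-2-yl]oxy}-3-methoxyphenyl]methyl]oxolan-2-one; 24 1-[(2S)-1-(benzyloxy)-3-(TBDPS-oxy)propan-2-yl]-5-(bromomethyl)-3-methoxy-2-(methoxymethoxy)benzene
Product: 26 (3R,4R)-3-[[3-[(2S)-1-(benzyloxy)-3-(TBDPS-oxy)propan-2-yl]-5-methoxy-4-(methoxymethoxy)phenyl]methyl]-4-[[4-{[(2R)-1-(benzyloxy)-3-(TBDPS-oxy)propan-2-yl]oxy}-3-methoxyphenyl]methyl]oxolan-2-one, via lithium enolate 25 (not isolated)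
Conditions: LiN(iPr)2, THF, −78 °C; then 24, DMPU, −78 to −40 °C
Reagents that add atoms: none
Why: Lactone enolate alkylation (SN2 on a benzylic bromide), in which the electrophile approaches enolate 25 anti to the C4 benzyl substituent, setting lactone C3 as R and giving the trans 3,4-disubstituted lactone.

Step 18
Reactants: 26 (3R,4R)-3-[[3-[(2S)-1-(benzyloxy)-3-(TBDPS-oxy)propan-2-yl]-5-methoxy-4-(methoxymethoxy)phenyl]methyl]-4-[[4-{[(2R)-1-(benzyloxy)-3-(TBDPS-oxy)propan-2-yl]oxy}-3-methoxyphenyl]methyl]oxolan-2-one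
Product: 27 (3R,4R)-3-[[3-[(2S)-1-hydroxy-3-(TBDPS-oxy)propan-2-yl]-5-methoxy-4-(methoxymethoxy)phenyl]methyl]-4-[[4-{[(2R)-1-hydroxy-3-(TBDPS-oxy)propan-2-yl]oxy}-3-methoxyphenyl]methyl]oxolan-2-one
Conditions: H2 (1 atm), Pd(OH)2/C, EtOAc/EtOH, rt
Reagents that add atoms: none
Why: Hydrogenolysis of the two alkyl benzyl ethers over palladium frees both primary alcohols at once, while the silyl ethers, the acetal, the aryl alkyl ether and the lactone are inert.

Step 19
Reactants: 27 (3R,4R)-3-[[3-[(2S)-1-hydroxy-3-(TBDPS-oxy)propan-2-yl]-5-methoxy-4-(methoxymethoxy)phenyl]methyl]-4-[[4-{[(2R)-1-hydroxy-3-(TBDPS-oxy)propan-2-yl]oxy}-3-methoxyphenyl]methyl]oxolan-2-one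
Product: 28 (3R,4R)-3-[[3-[(2R)-1-oxo-3-(TBDPS-oxy)propan-2-yl]-5-methoxy-4-(methoxymethoxy)phenyl]methyl]-4-[[4-{[(2S)-1-oxo-3-(TBDPS-oxy)propan-2-yl]oxy}-3-methoxyphenyl]methyl]oxolan-2-one
Conditions: Dess–Martin periodinane, NaHCO3, CH2Cl2, 0 °C to rt
Reagents that add atoms: none
Why: Dess–Martin oxidation of both primary alcohols under buffered, base-free conditions should give the dialdehyde without epimerising the two alpha centres; it is used crude and cold.

Step 20
Reactants: 29 4-bromo-2-methoxyphenol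
Product: 30 1-(benzyloxy)-4-bromo-2-methoxybenzene
Conditions: BnBr, K2CO3, DMF, rt
Reagents that add atoms: benzyl bromide, BrCc1ccccc1
Why: Williamson benzylation of the phenol gives the protected precursor of the aryl nucleophile.

Step 21
Reactants: 28 (3R,4R)-3-[[3-[(2R)-1-oxo-3-(TBDPS-oxy)propan-2-yl]-5-methoxy-4-(methoxymethoxy)phenyl]methyl]-4-[[4-{[(2S)-1-oxo-3-(TBDPS-oxy)propan-2-yl]oxy}-3-methoxyphenyl]methyl]oxolan-2-one; 30 1-(benzyloxy)-4-bromo-2-methoxybenzene
Product: 33 (3R,4R)-3-[[3-[(1R,2R)-1-(4-benzyloxy-3-methoxyphenyl)-1-hydroxy-3-(TBDPS-oxy)propan-2-yl]-5-methoxy-4-(methoxymethoxy)phenyl]methyl]-4-[[4-{[(1R,2S)-1-(4-benzyloxy-3-methoxyphenyl)-1-hydroxy-3-(TBDPS-oxy)propan-2-yl]oxy}-3-methoxyphenyl]methyl]oxolan-2-one, via aryllithium 31 (not isolated), via aryltitanium reagent 32 (not isolated)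
Conditions: 30 (5 equiv), n-BuLi, THF, −78 °C; ClTi(OiPr)3, −78 to −40 °C; then 28, THF, −78 to −10 °C; aq NH4Cl
Reagents that add atoms: none
Why: Bromine–lithium exchange on 30 and transmetalation with ClTi(OiPr)3 give the aryl reagent of tetravalent titanium 32, which coordinates each aldehyde oxygen and transfers its aryl group through a four-centre transition state, forming the ring A–G1 and ring D–C2 bonds in one operation. The closest known reaction type is the chemoselective 1,2-addition of organotitanium triisopropoxides to alpha-alkoxy and alpha-aryl aldehydes in the presence of esters, used here on both ends of one dialdehyde. No ring is closed in this step. At G1 the polar Felkin–Anh arrangement places the aryloxy group anti to the incoming aryl group, with hydrogen and not the silyloxymethyl group flanking its path, which should give the anti (erythro) 1R,2S pair; at C2 the steric Felkin–Anh arrangement with ring C anti to the nucleophile should give the 1R carbinol, a configuration that is erased in step 22. The step needs aldehyde-over-lactone selectivity and no enolisation of the two alpha centres, both secured by the low basicity and low ester reactivity of the titanium reagent at low temperature, and it needs non-chelation control at G1, secured by the weakly coordinating aryloxy oxygen and the bulky silyl ether that keeps the beta oxygen off the metal.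

Step 22
Reactants: 33 (3R,4R)-3-[[3-[(1R,2R)-1-(4-benzyloxy-3-methoxyphenyl)-1-hydroxy-3-(TBDPS-oxy)propan-2-yl]-5-methoxy-4-(methoxymethoxy)phenyl]methyl]-4-[[4-{[(1R,2S)-1-(4-benzyloxy-3-methoxyphenyl)-1-hydroxy-3-(TBDPS-oxy)propan-2-yl]oxy}-3-methoxyphenyl]methyl]oxolan-2-one
Product: 35 (3R,4R)-3-[[(2S,3R)-2-(4-benzyloxy-3-methoxyphenyl)-7-methoxy-3-(TBDPS-oxymethyl)-2,3-dihydro-1-benzofuran-5-yl]methyl]-4-[[4-{[(1R,2S)-1-(4-benzyloxy-3-methoxyphenyl)-1-hydroxy-3-(TBDPS-oxy)propan-2-yl]oxy}-3-methoxyphenyl]methyl]oxolan-2-one, via free phenol 34 (not isolated)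
Conditions: CF3CO2H/H2O (9:1, 10 vol%), CH2Cl2, 0 °C; then aq NaHCO3
Reagents that add atoms: none
Why: Acid cleaves the aryl methoxymethyl acetal to phenol 34 and ionises the C2 carbinol to the cation stabilised by the para-benzyloxy group of ring D, which the phenol oxygen captures in a 5-exo SN1 etherification anti to the C3 substituent to set C2 as S (trans ring), while the G1 carbinol, with an electron-withdrawing aryloxy neighbour and no internal nucleophile, should ionise far more slowly.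

Step 23
Reactants: 35 (3R,4R)-3-[[(2S,3R)-2-(4-benzyloxy-3-methoxyphenyl)-7-methoxy-3-(TBDPS-oxymethyl)-2,3-dihydro-1-benzofuran-5-yl]methyl]-4-[[4-{[(1R,2S)-1-(4-benzyloxy-3-methoxyphenyl)-1-hydroxy-3-(TBDPS-oxy)propan-2-yl]oxy}-3-methoxyphenyl]methyl]oxolan-2-one
Product: 36 (3R,4R)-3-[[(2S,3R)-2-(4-benzyloxy-3-methoxyphenyl)-3-(hydroxymethyl)-7-methoxy-2,3-dihydro-1-benzofuran-5-yl]methyl]-4-[[4-{[(1R,2S)-1-(4-benzyloxy-3-methoxyphenyl)-1,3-dihydroxypropan-2-yl]oxy}-3-methoxyphenyl]methyl]oxolan-2-one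
Conditions: Bu4NF, AcOH, THF, rt
Reagents that add atoms: none
Why: Fluoride-mediated desilylation (Si–F bond formation) removes both TBDPS groups, with acetic acid buffering the alkoxides so that the lactone and the benzylic centres are untouched.

Step 24
Reactants: 36 (3R,4R)-3-[[(2S,3R)-2-(4-benzyloxy-3-methoxyphenyl)-3-(hydroxymethyl)-7-methoxy-2,3-dihydro-1-benzofuran-5-yl]methyl]-4-[[4-{[(1R,2S)-1-(4-benzyloxy-3-methoxyphenyl)-1,3-dihydroxypropan-2-yl]oxy}-3-methoxyphenyl]methyl]oxolan-2-one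
Product: 37 (3R,4R)-4-[[4-{[(1R,2S)-1,3-dihydroxy-1-(4-hydroxy-3-methoxyphenyl)propan-2-yl]oxy}-3-methoxyphenyl]methyl]-3-[[(2S,3R)-2-(4-hydroxy-3-methoxyphenyl)-3-(hydroxymethyl)-7-methoxy-2,3-dihydro-1-benzofuran-5-yl]methyl]oxolan-2-one (CNP0265599.1)
Conditions: H2 (1 atm), Pd/C, EtOAc/MeOH, rt
Reagents that add atoms: none
Why: Hydrogenolysis of the two aryl benzyl ethers over palladium under neutral conditions at atmospheric pressure should free the phenols of rings A and D faster than the benzylic C–O bonds at G1 and C2 are attacked.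

**Compound list**

1 | (2R)-3-(benzyloxy)propane-1,2-diol | OC[C@@H](O)COCc1ccccc1 | starting material
2 | (2S)-1-(benzyloxy)-3-[(tert-butyldiphenylsilyl)oxy]propan-2-ol | CC(C)(C)[Si](c1ccccc1)(c1ccccc1)OC[C@@H](O)COCc1ccccc1 | intermediate
3 | vanillin (4-hydroxy-3-methoxybenzaldehyde) | COc1cc(C=O)ccc1O | starting material
4 | 4-{[(2R)-1-(benzyloxy)-3-(TBDPS-oxy)propan-2-yl]oxy}-3-methoxybenzaldehyde | O=Cc1ccc(O[C@@H](CO[Si](c2ccccc2)(c2ccccc2)C(C)(C)C)COCc2ccccc2)c(OC)c1 | intermediate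
5 | dimethyl succinate | COC(=O)CCC(=O)OC | starting material
6 | (3E)-4-[4-{[(2R)-1-(benzyloxy)-3-(TBDPS-oxy)propan-2-yl]oxy}-3-methoxyphenyl]-3-(methoxycarbonyl)but-3-enoic acid | OC(=O)C/C(C(=O)OC)=C\c1ccc(O[C@@H](CO[Si](c2ccccc2)(c2ccccc2)C(C)(C)C)COCc2ccccc2)c(OC)c1 | intermediate
7 | (3R)-4-[4-{[(2R)-1-(benzyloxy)-3-(TBDPS-oxy)propan-2-yl]oxy}-3-methoxyphenyl]-3-(methoxycarbonyl)butanoic acid | OC(=O)C[C@H](C(=O)OC)Cc1ccc(O[C@@H](CO[Si](c2ccccc2)(c2ccccc2)C(C)(C)C)COCc2ccccc2)c(OC)c1 | intermediate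
8 | (3R)-4-[4-{[(2R)-1-(benzyloxy)-3-(TBDPS-oxy)propan-2-yl]oxy}-3-methoxyphenyl]-3-(hydroxymethyl)butanoic acid | OC(=O)C[C@H](CO)Cc1ccc(O[C@@H](CO[Si](c2ccccc2)(c2ccccc2)C(C)(C)C)COCc2ccccc2)c(OC)c1 | intermediate
9 | (4R)-4-[[4-{[(2R)-1-(benzyloxy)-3-(TBDPS-oxy)propan-2-yl]oxy}-3-methoxyphenyl]methyl]oxolan-2-one | O=C1C[C@@H](Cc2ccc(O[C@@H](CO[Si](c3ccccc3)(c3ccccc3)C(C)(C)C)COCc3ccccc3)c(OC)c2)CO1 | intermediate
10 | 5-bromovanillin (3-bromo-4-hydroxy-5-methoxybenzaldehyde) | COc1cc(C=O)cc(Br)c1O | starting material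
11 | 3-bromo-5-methoxy-4-(methoxymethoxy)benzaldehyde | COCOc1c(Br)cc(C=O)cc1OC | intermediate
12 | [3-bromo-5-methoxy-4-(methoxymethoxy)phenyl]methanol | COCOc1c(Br)cc(CO)cc1OC | intermediate
13 | {[3-bromo-5-methoxy-4-(methoxymethoxy)phenyl]methoxy}(tert-butyl)dimethylsilane | COCOc1c(Br)cc(CO[Si](C)(C)C(C)(C)C)cc1OC | intermediate
14 | ethyl 2-[5-(TBS-oxymethyl)-3-methoxy-2-(methoxymethoxy)phenyl]acetate | CCOC(=O)Cc1cc(CO[Si](C)(C)C(C)(C)C)cc(OC)c1OCOC | intermediate
15 | 2-[5-(TBS-oxymethyl)-3-methoxy-2-(methoxymethoxy)phenyl]acetic acid | OC(=O)Cc1cc(CO[Si](C)(C)C(C)(C)C)cc(OC)c1OCOC | intermediate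
16 | (4R)-4-benzyl-1,3-oxazolidin-2-one | O=C1N[C@H](Cc2ccccc2)CO1 | starting material
17 | mixed anhydride of 15 with pivalic acid | CC(C)(C)C(=O)OC(=O)Cc1cc(CO[Si](C)(C)C(C)(C)C)cc(OC)c1OCOC | intermediate
18 | (4R)-4-benzyl-3-{2-[5-(TBS-oxymethyl)-3-methoxy-2-(methoxymethoxy)phenyl]acetyl}-1,3-oxazolidin-2-one | O=C1OC[C@@H](Cc2ccccc2)N1C(=O)Cc1cc(CO[Si](C)(C)C(C)(C)C)cc(OC)c1OCOC | intermediate
19 | sodium Z-enolate of 18 | [Na+].[O-]/C(=C\c1cc(CO[Si](C)(C)C(C)(C)C)cc(OC)c1OCOC)N1C(=O)OC[C@H]1Cc1ccccc1 | intermediate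
20 | (4R)-4-benzyl-3-{(2S)-3-(benzyloxy)-2-[5-(TBS-oxymethyl)-3-methoxy-2-(methoxymethoxy)phenyl]propanoyl}-1,3-oxazolidin-2-one | O=C1OC[C@@H](Cc2ccccc2)N1C(=O)[C@H](COCc1ccccc1)c1cc(CO[Si](C)(C)C(C)(C)C)cc(OC)c1OCOC | intermediate
21 | (2R)-3-(benzyloxy)-2-[5-(TBS-oxymethyl)-3-methoxy-2-(methoxymethoxy)phenyl]propan-1-ol | OC[C@H](COCc1ccccc1)c1cc(CO[Si](C)(C)C(C)(C)C)cc(OC)c1OCOC | intermediate
22 | tert-butyl{(2S)-3-(benzyloxy)-2-[5-(TBS-oxymethyl)-3-methoxy-2-(methoxymethoxy)phenyl]propoxy}diphenylsilane | CC(C)(C)[Si](c1ccccc1)(c1ccccc1)OC[C@H](COCc1ccccc1)c1cc(CO[Si](C)(C)C(C)(C)C)cc(OC)c1OCOC | intermediate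
23 | {3-[(2S)-1-(benzyloxy)-3-(TBDPS-oxy)propan-2-yl]-5-methoxy-4-(methoxymethoxy)phenyl}methanol | CC(C)(C)[Si](c1ccccc1)(c1ccccc1)OC[C@H](COCc1ccccc1)c1cc(CO)cc(OC)c1OCOC | intermediate
24 | 1-[(2S)-1-(benzyloxy)-3-(TBDPS-oxy)propan-2-yl]-5-(bromomethyl)-3-methoxy-2-(methoxymethoxy)benzene | CC(C)(C)[Si](c1ccccc1)(c1ccccc1)OC[C@H](COCc1ccccc1)c1cc(CBr)cc(OC)c1OCOC | intermediate
25 | lithium enolate of 9 | [Li+].[O-]C1=C[C@@H](Cc2ccc(O[C@@H](CO[Si](c3ccccc3)(c3ccccc3)C(C)(C)C)COCc3ccccc3)c(OC)c2)CO1 | intermediate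
26 | (3R,4R)-3-[[3-[(2S)-1-(benzyloxy)-3-(TBDPS-oxy)propan-2-yl]-5-methoxy-4-(methoxymethoxy)phenyl]methyl]-4-[[4-{[(2R)-1-(benzyloxy)-3-(TBDPS-oxy)propan-2-yl]oxy}-3-methoxyphenyl]methyl]oxolan-2-one | c1ccccc1COC[C@H](CO[Si](c1ccccc1)(c1ccccc1)C(C)(C)C)Oc1ccc(C[C@H]2COC(=O)[C@@H]2Cc2cc(OC)c(OCOC)c(c2)[C@H](CO[Si](c2ccccc2)(c2ccccc2)C(C)(C)C)COCc2ccccc2)cc1OC | intermediate
27 | (3R,4R)-3-[[3-[(2S)-1-hydroxy-3-(TBDPS-oxy)propan-2-yl]-5-methoxy-4-(methoxymethoxy)phenyl]methyl]-4-[[4-{[(2R)-1-hydroxy-3-(TBDPS-oxy)propan-2-yl]oxy}-3-methoxyphenyl]methyl]oxolan-2-one | OC[C@H](CO[Si](c1ccccc1)(c1ccccc1)C(C)(C)C)Oc1ccc(C[C@H]2COC(=O)[C@@H]2Cc2cc(OC)c(OCOC)c(c2)[C@H](CO[Si](c2ccccc2)(c2ccccc2)C(C)(C)C)CO)cc1OC | intermediate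
28 | (3R,4R)-3-[[3-[(2R)-1-oxo-3-(TBDPS-oxy)propan-2-yl]-5-methoxy-4-(methoxymethoxy)phenyl]methyl]-4-[[4-{[(2S)-1-oxo-3-(TBDPS-oxy)propan-2-yl]oxy}-3-methoxyphenyl]methyl]oxolan-2-one (core dialdehyde) | O=C[C@H](CO[Si](c1ccccc1)(c1ccccc1)C(C)(C)C)Oc1ccc(C[C@H]2COC(=O)[C@@H]2Cc2cc(OC)c(OCOC)c(c2)[C@H](CO[Si](c2ccccc2)(c2ccccc2)C(C)(C)C)C=O)cc1OC | intermediate
29 | 4-bromo-2-methoxyphenol | COc1cc(Br)ccc1O | starting material
30 | 1-(benzyloxy)-4-bromo-2-methoxybenzene | COc1cc(Br)ccc1OCc1ccccc1 | intermediate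
31 | (4-benzyloxy-3-methoxyphenyl)lithium | [Li]c1ccc(OCc2ccccc2)c(OC)c1 | intermediate
32 | (4-benzyloxy-3-methoxyphenyl)titanium triisopropoxide | CC(C)O[Ti](OC(C)C)(OC(C)C)c1ccc(OCc2ccccc2)c(OC)c1 | intermediate
33 | (3R,4R)-3-[[3-[(1R,2R)-1-(4-benzyloxy-3-methoxyphenyl)-1-hydroxy-3-(TBDPS-oxy)propan-2-yl]-5-methoxy-4-(methoxymethoxy)phenyl]methyl]-4-[[4-{[(1R,2S)-1-(4-benzyloxy-3-methoxyphenyl)-1-hydroxy-3-(TBDPS-oxy)propan-2-yl]oxy}-3-methoxyphenyl]methyl]oxolan-2-one (bis-carbinol) | COc1cc([C@@H](O)[C@H](CO[Si](c2ccccc2)(c2ccccc2)C(C)(C)C)Oc2ccc(C[C@H]3COC(=O)[C@@H]3Cc3cc(OC)c(OCOC)c(c3)[C@H](CO[Si](c3ccccc3)(c3ccccc3)C(C)(C)C)[C@@H](O)c3ccc(OCc4ccccc4)c(OC)c3)cc2OC)ccc1OCc1ccccc1 | intermediate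
34 | free ring C phenol of 33 (MOM removed) | COc1cc([C@@H](O)[C@H](CO[Si](c2ccccc2)(c2ccccc2)C(C)(C)C)Oc2ccc(C[C@H]3COC(=O)[C@@H]3Cc3cc(OC)c(O)c(c3)[C@H](CO[Si](c3ccccc3)(c3ccccc3)C(C)(C)C)[C@@H](O)c3ccc(OCc4ccccc4)c(OC)c3)cc2OC)ccc1OCc1ccccc1 | intermediate
35 | (3R,4R)-3-[[(2S,3R)-2-(4-benzyloxy-3-methoxyphenyl)-7-methoxy-3-(TBDPS-oxymethyl)-2,3-dihydro-1-benzofuran-5-yl]methyl]-4-[[4-{[(1R,2S)-1-(4-benzyloxy-3-methoxyphenyl)-1-hydroxy-3-(TBDPS-oxy)propan-2-yl]oxy}-3-methoxyphenyl]methyl]oxolan-2-one | COc1cc([C@@H](O)[C@H](CO[Si](c2ccccc2)(c2ccccc2)C(C)(C)C)Oc2ccc(C[C@H]3COC(=O)[C@@H]3Cc3cc(OC)c4c(c3)[C@H](CO[Si](c3ccccc3)(c3ccccc3)C(C)(C)C)[C@@H](c3ccc(OCc5ccccc5)c(OC)c3)O4)cc2OC)ccc1OCc1ccccc1 | intermediate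
36 | (3R,4R)-3-[[(2S,3R)-2-(4-benzyloxy-3-methoxyphenyl)-3-(hydroxymethyl)-7-methoxy-2,3-dihydro-1-benzofuran-5-yl]methyl]-4-[[4-{[(1R,2S)-1-(4-benzyloxy-3-methoxyphenyl)-1,3-dihydroxypropan-2-yl]oxy}-3-methoxyphenyl]methyl]oxolan-2-one | COc1cc([C@@H](O)[C@H](CO)Oc2ccc(C[C@H]3COC(=O)[C@@H]3Cc3cc(OC)c4c(c3)[C@H](CO)[C@@H](c3ccc(OCc5ccccc5)c(OC)c3)O4)cc2OC)ccc1OCc1ccccc1 | intermediate
37 | CNP0265599.1, (3R,4R)-4-[[4-{[(1R,2S)-1,3-dihydroxy-1-(4-hydroxy-3-methoxyphenyl)propan-2-yl]oxy}-3-methoxyphenyl]methyl]-3-[[(2S,3R)-2-(4-hydroxy-3-methoxyphenyl)-3-(hydroxymethyl)-7-methoxy-2,3-dihydro-1-benzofuran-5-yl]methyl]oxolan-2-one | COc1cc([C@@H](O)[C@H](CO)Oc2ccc(C[C@H]3COC(=O)[C@@H]3Cc3cc(OC)c4c(c3)[C@H](CO)[C@@H](c3ccc(O)c(OC)c3)O4)cc2OC)ccc1O | target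

**Step count and risks**

Total step count: 24. Longest linear sequence: 18 steps (steps 6 to 19 and 21 to 24, from 5-bromovanillin 10).

The three steps most likely to fail:

Step 21. Attack on the other face of the alpha-aryloxy aldehyde would erode the anti preference at G1 and give the G1 epimer beside 33; enolisation of the alpha-aryl aldehyde is the second danger and is answered by keeping 28 cold and using it at once. Fallback, setting out from dialdehyde 28 and coming back at 35: the addition is run as in step 21 and the mixture of 33 and its G1 epimer, the threo bis-carbinol F1, is taken through the acid treatment of step 22, where C2 is erased in any case. This gives 35 together with its G1 epimer, the threo dihydrobenzofuran F2. The only free hydroxyl of both, at G1, is oxidised with Dess–Martin periodinane, so the two epimers converge on the aryl ketone F3. Reduction with Zn(BH4)2 in Et2O at −30 °C under chelation control (zinc held between the ketone oxygen and the ether oxygens of ring B) should return the anti carbinol 35. G1 is then set by hydride delivery to a ketone instead of aryl delivery to an aldehyde.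

Step 22. Competing ionisation at G1 (epimerisation or loss of the ring B ether), or a cis/trans mixture at C2 if capture of the cation is not selective. Fallback, setting out from 33 and coming back at 35, with no cation involved: the acetal is removed without protic acid (Me3SiOTf, 2,2'-bipyridyl, CH2Cl2, 0 °C, then water), giving phenol 34, now isolated. The ring is closed by intramolecular Mitsunobu etherification (PPh3 and DIAD, 1 equiv each, THF, 0 °C). The phenol can reach only C2 and displaces its activated hydroxyl with inversion, so the (R)-carbinol expected from step 21 becomes the (2S) centre of the trans ring. This fallback depends on the C2 carbinol being one epimer and makes no compound outside the compound list.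

Step 12. Slow or O-selective alkylation of the hindered enolate, beta-elimination of benzyl alcohol from the product, or erosion of the diastereoselectivity. Fallback, setting out from aryl bromide 13 and coming back at 21, by enzymatic desymmetrisation instead of auxiliary control:
- Pd(OAc)2/P(tBu)3-catalysed coupling of 13 with diethyl malonate (K3PO4, toluene, 80 °C) gives the diethyl arylmalonate F4.
- LiAlH4 in THF at 0 °C gives the prochiral 2-arylpropane-1,3-diol F5.
- Acetylation with vinyl acetate and the lipase from Burkholderia cepacia desymmetrises it to the (S)-monoacetate F6.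
- Benzylation of the free hydroxyl under neutral conditions (2-benzyloxy-1-methylpyridinium triflate, MgO, PhCF3, 85 °C) gives the benzyl ether acetate F7, and K2CO3 in MeOH returns alcohol 21.
- If the enzyme acetylates the other arm and gives the (R)-monoacetate F8, the order is reversed: silylation (TBDPSCl, imidazole) gives the silyl ether acetate F9, methanolysis gives the silyl ether alcohol F10, and the same neutral benzylation comes back at 22.

Further compounds
F1 | step 21 | G1 epimer of 33 (threo bis-carbinol, 1S at G1) | COc1cc([C@H](O)[C@H](CO[Si](c2ccccc2)(c2ccccc2)C(C)(C)C)Oc2ccc(C[C@H]3COC(=O)[C@@H]3Cc3cc(OC)c(OCOC)c(c3)[C@H](CO[Si](c3ccccc3)(c3ccccc3)C(C)(C)C)[C@@H](O)c3ccc(OCc4ccccc4)c(OC)c3)cc2OC)ccc1OCc1ccccc1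
F2 | step 21 | G1 epimer of 35 (threo dihydrobenzofuran, 1S at G1) | COc1cc([C@H](O)[C@H](CO[Si](c2ccccc2)(c2ccccc2)C(C)(C)C)Oc2ccc(C[C@H]3COC(=O)[C@@H]3Cc3cc(OC)c4c(c3)[C@H](CO[Si](c3ccccc3)(c3ccccc3)C(C)(C)C)[C@@H](c3ccc(OCc5ccccc5)c(OC)c3)O4)cc2OC)ccc1OCc1ccccc1
F3 | step 21 | G1 aryl ketone derived from 35 and F2 | COc1cc(C(=O)[C@H](CO[Si](c2ccccc2)(c2ccccc2)C(C)(C)C)Oc2ccc(C[C@H]3COC(=O)[C@@H]3Cc3cc(OC)c4c(c3)[C@H](CO[Si](c3ccccc3)(c3ccccc3)C(C)(C)C)[C@@H](c3ccc(OCc5ccccc5)c(OC)c3)O4)cc2OC)ccc1OCc1ccccc1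
F0 | step 22 | none | none
F4 | step 12 | diethyl 2-[5-(TBS-oxymethyl)-3-methoxy-2-(methoxymethoxy)phenyl]propanedioate | CCOC(=O)C(C(=O)OCC)c1cc(CO[Si](C)(C)C(C)(C)C)cc(OC)c1OCOC
F5 | step 12 | 2-[5-(TBS-oxymethyl)-3-methoxy-2-(methoxymethoxy)phenyl]propane-1,3-diol | OCC(CO)c1cc(CO[Si](C)(C)C(C)(C)C)cc(OC)c1OCOC
F6 | step 12 | (2S)-3-hydroxy-2-[5-(TBS-oxymethyl)-3-methoxy-2-(methoxymethoxy)phenyl]propyl acetate | CC(=O)OC[C@H](CO)c1cc(CO[Si](C)(C)C(C)(C)C)cc(OC)c1OCOC
F7 | step 12 | (2S)-3-(benzyloxy)-2-[5-(TBS-oxymethyl)-3-methoxy-2-(methoxymethoxy)phenyl]propyl acetate | CC(=O)OC[C@H](COCc1ccccc1)c1cc(CO[Si](C)(C)C(C)(C)C)cc(OC)c1OCOC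
F8 | step 12 | (2R)-3-hydroxy-2-[5-(TBS-oxymethyl)-3-methoxy-2-(methoxymethoxy)phenyl]propyl acetate | OC[C@H](COC(C)=O)c1cc(CO[Si](C)(C)C(C)(C)C)cc(OC)c1OCOC
F9 | step 12 | (2S)-3-(TBDPS-oxy)-2-[5-(TBS-oxymethyl)-3-methoxy-2-(methoxymethoxy)phenyl]propyl acetate | CC(C)(C)[Si](c1ccccc1)(c1ccccc1)OC[C@H](COC(C)=O)c1cc(CO[Si](C)(C)C(C)(C)C)cc(OC)c1OCOC
F10 | step 12 | (2S)-3-(TBDPS-oxy)-2-[5-(TBS-oxymethyl)-3-methoxy-2-(methoxymethoxy)phenyl]propan-1-ol | CC(C)(C)[Si](c1ccccc1)(c1ccccc1)OC[C@H](CO)c1cc(CO[Si](C)(C)C(C)(C)C)cc(OC)c1OCOC
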